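The ratio I freeze here is between how far the two mirror-image substrates have gone. If both meet the same catalyst and reagent at each instant, those cancel from the ratio of their rates, so it needs no account of the time course.

| flask | left-handed substrate | right-handed substrate | solid reagent | precatalyst | remark | time |
|---|---|---|---|---|---|---|
| epsilon | 0.40 M | 0.40 M | 0.75 equiv | 7 mol% | run made earlier |  |
| beta | 0.40 M | 0.40 M | 1.1 equiv | 7 mol% | run made earlier |  |
| delta | 0.40 M | 0.40 M | 1.5 equiv | 10 mol% | run made earlier |  |
| ash | 0.40 M | 0.40 M | 1.50 equiv | 7 mol% |  | 12 h |
| maple | 0.40 M | 0.40 M | 1.50 equiv | 7 mol% |  | 20 h |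

| run | time / h | left-handed product / % | right-handed product / % |
|---|---|---|---|
| epsilon | 0.833 | 1.3 | 0 |
| epsilon | 1.33 | 5.8 | 0 |
| epsilon | 2.00 | 13.9 | 1.3 |
| epsilon | 4.00 | 23.4 | 1.6 |
| epsilon | 6.00 | 28.6 | 0.2 |
| epsilon | 10.0 | 28.4 | 0 |
| beta | 0.833 | 2.6 | 0 |
| beta | 1.33 | 5.4 | 0 |
| beta | 2.00 | 14.9 | 1.7 |
| beta | 4.00 | 33.1 | 2.2 |
| beta | 6.00 | 39.6 | 0.7 |
| beta | 10.0 | 40.4 | 0 |
| delta | 0.833 | 0 | 1.0 |
| delta | 1.33 | 7.5 | 0 |
| delta | 2.50 | 25.7 | 0 |
| delta | 5.00 | 44.0 | 0.8 |
| delta | 10.0 | 48.3 | 2.7 |

(scatter of a reading: 1 percentage point)

- free catalyst is single-handed; left-handed substrate and right-handed substrate are mirror images of each other, charged as a racemate, each of them at the stated concentration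
- solid reagent is a solid; its amount is given per volume of the solution
- at the start none of the solid reagent is in solution
- an excess is the difference of the two amounts in percent of their sum
- an excess is below zero if the other one leads

- which of the two ends with the higher excess of left-handed product over right-handed product in the product ("neither" if they lie within 2 percentage points) (ash / maple / neither)
- excess of left-handed product over right-handed product in the product at the end, ash
- excess of left-handed product over right-handed product in the product at the end, maple

At 0.833 h the beta run reads 2.6 % left-handed product; none of the solid reagent is in solution at the start. Between 2.00 h and 4.00 h this climbs from 14.9 % to 33.1 %, while right-handed product reads 2.2 %. Then it stops, at 39.6 % and 40.4 %, with 19.2 % of the left-handed substrate still there.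

I take the late zeros of right-handed product as scatter of 1 percentage point around a small amount, not as a loss. Pooled over the last readings of the three runs, the ratio reads 106. This is my selectivity factor, the logarithm of the fraction of left-handed substrate remaining over that of the right-handed substrate. Its right-handed side rests on one non-zero reading, 2.7 %, so I hold it loosely.

For ash and maple I borrow delta's last 48.3 % as the stopping point, though they carry 7 mol% precatalyst against 10 mol%. The factor then gives 1.57 % right-handed product, an excess of 93.7 %. Beta stood still within scatter after 6.00 h, so I expect ash and maple to end alike.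

The forecast differs: 88 % for ash (76 % to 97 %), 97 % for maple (82 % to 100 %), and so maple, reading right-handed product as “unstable and lost once reagent is gone”.

The flasks give 95.8 % for ash and 95.6 % for maple, so the answer is neither.

    coupling partner + free catalyst + right-handed substrate → free catalyst + right-handed product (k = 0.0179 /M²/min)
    free catalyst → spent catalyst (k = 0.00539 /min)
    solid reagent ⇌ coupling partner, rate k3*(cs3 - [coupling partner]) while solid is left; crystals form when [coupling partner] > cs3 (solubility = 0.390 M, k = 0.0138 /min)
    coupling partner + free catalyst + left-handed substrate → free catalyst + left-handed product (k = 2.33 /M²/min)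
    coupling partner + precatalyst → free catalyst + spent reagent (k = 0.0422 /M/min)

Ash ends with 7.1 % of its left-handed substrate and 1.01 % right-handed product, a factor of 130. With that factor, the neighbour of ash at 18 mol% precatalyst, keeping 1.0 % of its left-handed substrate, comes to 1.74 % right-handed product; it holds 1.72 %, an excess of 93.3 %. Ash at 12 h still has 5.03 % of its catalyst free. By 120 h that is 0 %, left-handed substrate slips from 3.53 % to 3.13 % of the two substrates charged, and the excess goes from 95.8 % to 95.6 %. Maple at 200 h stands at 95.6 %.

Readings and results stem from a simulated flask for an exercise; scatter was added.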